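The ten-membered carbocycle is traced back to a thirteen-membered diallyl ether by disconnecting C6–C7 and reconnecting O6 to C13. One [2,3]-Wittig shift forms C6–C7, contracts the ring, frees O6 as the carbinol and turns C13 into the methylene on C11, setting C6 and C7 together. It exploits the C6 carbinol beside C7 carrying the C11(=C13)–C12 unit on the ten-membered ring, the atoms of the later methylene lactone ring. The precursor is the cyclic ether C6–O–C13 with the E C7=C11 bond, C12 hydroxymethyl, 1(10)E and 4Z alkenes, C3 OTBDPS and C8 OTBS; C8 is epimeric to the target there and inverted at the esterification.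

Key step: step 21

Remark on the chemistry: atoms carry germacrane numbers throughout (C1–C10 ring, C11–C13 on C7, C14 on C10, C15 on C4); the contraction is assumed to add C6 to the face of C7=C11 anti to the C8–O bond (H8 in the alkene plane to avoid A(1,3) strain with C12, silyloxy group pseudo-equatorial on the forming ring), whereas the target has the new bond syn to C8–O, so C8 is carried as 8S through the contraction and inverted in step 24; the series with C8 as in the target throughout is the fallback to step 21.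

Step 1
Reactants: 1 (R)-glycidol
Product: 2 (S)-2-[(4-methoxybenzyloxy)methyl]oxirane
Conditions: NaH, 4-methoxybenzyl chloride, n-Bu4NI (cat.), DMF, 0 °C to rt
Reagents that add atoms: 4-methoxybenzyl chloride, COc1ccc(CCl)cc1
Why: Williamson etherification of the primary alkoxide with a benzylic chloride; no bond to the stereocentre is touched, and the descriptor changes from R to S only because the substituent priorities change.

Step 2
Reactants: 2 (S)-2-[(4-methoxybenzyloxy)methyl]oxirane
Product: 3 (S)-1-(4-methoxybenzyloxy)pent-4-yn-2-ol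
Conditions: LiC≡CH·H2NCH2CH2NH2, DMSO, rt; then H2O
Reagents that add atoms: lithium acetylide–ethylenediamine complex, [Li+].[C-]#C.NCCN
Why: SN2 opening of the terminal epoxide at its CH2 carbon (C9) by the acetylide, which leaves the carbinol carbon C8 with the configuration brought in by 1 (8S).

Step 3
Reactants: 3 (S)-1-(4-methoxybenzyloxy)pent-4-yn-2-ol
Product: 4 TBS ether of 3
Conditions: TBSCl, imidazole, DMF, rt
Reagents that add atoms: tert-butyldimethylsilyl chloride, CC(C)(C)[Si](C)(C)Cl
Why: Silyl ether formation on a secondary alcohol; the bulky group is wanted later as the anti, pseudo-equatorial substituent on C8 in the ring contraction.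

Step 4
Reactants: 4 TBS ether of 3
Product: 7 (3E,6S)-6-(tert-butyldimethylsilyloxy)-7-(4-methoxybenzyloxy)-4-methylhept-3-en-1-ol, via alkenyldimethylalane 5 (not isolated), via lithium alanate 6 (not isolated)
Conditions: Me3Al, Cp2ZrCl2 (0.25 equiv), CH2Cl2, 0 °C to rt; solvent change to hexane–THF; n-BuLi, −30 °C; ethylene oxide, −30 °C to rt; aq. potassium sodium tartrate
Reagents that add atoms: trimethylaluminium, C[Al](C)C; ethylene oxide, C1CO1
Why: Negishi zirconium-catalysed syn-carboalumination of the terminal alkyne puts the methyl group (C14) on C10 and aluminium on C1, which fixes the 1(10)E geometry, and the derived alanate opens ethylene oxide by SN2 to add C2 and C3.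

Step 5
Reactants: 8 but-2-yn-1-ol
Product: 10 (Z)-3-iodobut-2-en-1-ol, via cyclic alkenylalanate 9 (not isolated)
Conditions: NaAlH2(OCH2CH2OCH3)2, THF, 0 °C to rt; then I2, −78 to 0 °C
Reagents that add atoms: iodine, II
Why: Hydroxyl-directed trans-hydroalumination of the propargylic alcohol places aluminium on C4 cis to C6, and iodinolysis with retention gives the Z iodide that carries the 4Z geometry.

Step 6
Reactants: 10 (Z)-3-iodobut-2-en-1-ol
Product: 11 (Z)-tert-butyl[(3-iodobut-2-en-1-yl)oxy]dimethylsilane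
Conditions: TBSCl, imidazole, DMF, rt
Reagents that add atoms: tert-butyldimethylsilyl chloride, CC(C)(C)[Si](C)(C)Cl
Why: Silyl ether formation; O6 becomes a primary allylic silyl ether that can later be removed beside the secondary ones.

Step 7
Reactants: 7 (3E,6S)-hept-3-en-1-ol
Product: 12 (3E,6S)-6-(tert-butyldimethylsilyloxy)-7-(4-methoxybenzyloxy)-4-methylhept-3-enal
Conditions: Dess–Martin periodinane, NaHCO3, CH2Cl2, 0 °C to rt; used crude
Reagents that add atoms: none
Why: Dess–Martin oxidation under buffered, neutral conditions, so that the β,γ-unsaturated aldehyde does not move into conjugation.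

Step 8
Reactants: 12 (3E,6S)-hept-3-enal; 11 (Z)-alkenyl iodide
Product: 13 (2Z,6E,9S)-1,9-bis(tert-butyldimethylsilyloxy)-10-(4-methoxybenzyloxy)-3,7-dimethyldeca-2,6-dien-4-ol as both epimers at the new carbinol (C3)
Conditions: CrCl2 (6 equiv), NiCl2 (2 mol %), DMF, rt
Reagents that add atoms: none
Why: Nozaki–Hiyama–Kishi coupling, in which divalent chromium with catalytic nickel turns the alkenyl iodide into an alkenylchromium species that adds to the enolisable aldehyde with retention of the Z geometry; C3 forms without control and is set in step 10.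

Step 9
Reactants: 13 allylic alcohol (C3 epimers)
Product: 14 (2Z,6E,9S)-1,9-bis(tert-butyldimethylsilyloxy)-10-(4-methoxybenzyloxy)-3,7-dimethyldeca-2,6-dien-4-one
Conditions: Dess–Martin periodinane, NaHCO3, CH2Cl2, 0 °C
Reagents that add atoms: none
Why: Dess–Martin oxidation of the allylic alcohol to the Z enone removes the uncontrolled centre, and the neutral conditions should keep the Z geometry and the skipped C1=C10 bond in place.

Step 10
Reactants: 14 Z enone
Product: 15 (2Z,4R,6E,9S)-1,9-bis(tert-butyldimethylsilyloxy)-10-(4-methoxybenzyloxy)-3,7-dimethyldeca-2,6-dien-4-ol (3R in germacrane numbers)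
Conditions: (S)-2-methyl-CBS-oxazaborolidine (0.5 equiv), catecholborane, toluene, −78 °C; then H2O
Reagents that add atoms: none
Why: Corey–Bakshi–Shibata reduction, in which the branched alkenyl group acts as the large and the CH2 group as the small substituent, so that the (S)-catalyst should deliver hydride to the face that gives the 3R allylic alcohol.

Step 11
Reactants: 15 (3R) allylic alcohol
Product: 16 TBDPS ether of 15
Conditions: TBDPSCl, imidazole, DMAP (cat.), DMF, rt to 40 °C
Reagents that add atoms: tert-butyl(chloro)diphenylsilane, CC(C)(C)[Si](Cl)(c1ccccc1)c1ccccc1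
Why: Silyl ether formation; the TBDPS group must outlast the later removal of both TBS groups.

Step 12
Reactants: 16 TBDPS ether
Product: 17 (2S,4E,7R,8Z)-2,10-bis(tert-butyldimethylsilyloxy)-7-(tert-butyldiphenylsilyloxy)-4,8-dimethyldeca-4,8-dien-1-ol
Conditions: DDQ, CH2Cl2–pH 7 buffer, 0 °C
Reagents that add atoms: none
Why: Oxidative cleavage of the 4-methoxybenzyl ether (hydride abstraction, then hydrolysis), which leaves silyl ethers and trisubstituted alkenes untouched.

Step 13
Reactants: 17 primary alcohol (C7)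
Product: 18 (2S,4E,7R,8Z)-2,10-bis(tert-butyldimethylsilyloxy)-7-(tert-butyldiphenylsilyloxy)-4,8-dimethyldeca-4,8-dienal
Conditions: Dess–Martin periodinane, NaHCO3, CH2Cl2, 0 °C; used crude
Reagents that add atoms: none
Why: Dess–Martin oxidation to the α-silyloxy aldehyde, which should keep its C8 configuration under these neutral conditions.

Step 14
Reactants: 18 α-silyloxy aldehyde
Product: 19 ethyl (2Z,4S,6E,9R,10Z)-2-bromo-4,12-bis(tert-butyldimethylsilyloxy)-9-(tert-butyldiphenylsilyloxy)-6,10-dimethyldodeca-2,6,10-trienoate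
Conditions: Ph3P=CHCO2Et, NBS, CH2Cl2, −20 °C; then 18, −20 °C to rt
Reagents that add atoms: ethyl (triphenylphosphoranylidene)acetate, CCOC(=O)C=P(c1ccccc1)(c1ccccc1)c1ccccc1; N-bromosuccinimide, O=C1CCC(=O)N1Br
Why: Wittig olefination with the bromo-stabilised ylide formed in the flask; stabilised ylides place the ester trans to the aldehyde residue, so bromine should end cis to C8 (Z) and the ester carbon C13 trans to C8.

Step 15
Reactants: 19 bromo enoate
Product: 20 ethyl (2Z,4S,6E,9R,10Z)-2-bromo-4-(tert-butyldimethylsilyloxy)-9-(tert-butyldiphenylsilyloxy)-12-hydroxy-6,10-dimethyldodeca-2,6,10-trienoate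
Conditions: HF·pyridine, pyridine, THF, 0 °C
Reagents that add atoms: none
Why: Desilylation with buffered HF·pyridine, which removes the unhindered primary allylic TBS ether far faster than the secondary TBS and TBDPS ethers.

Step 16
Reactants: 20 primary allylic alcohol (C6)
Product: 21 ethyl (2Z,4S,6E,9R,10Z)-2-bromo-4-(tert-butyldimethylsilyloxy)-9-(tert-butyldiphenylsilyloxy)-12-chloro-6,10-dimethyldodeca-2,6,10-trienoate
Conditions: NCS, Me2S, CH2Cl2, −20 to 0 °C
Reagents that add atoms: N-chlorosuccinimide, O=C1CCC(=O)N1Cl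
Why: Corey–Kim chlorination (SN2 of chloride on the alkoxysulfonium ion), which converts the primary allylic alcohol to the chloride without allylic transposition and leaves the enoate and the alkenyl bromide alone.

Step 17
Reactants: 21 chloro ester
Product: 22 (2Z,4S,6E,9R,10Z)-2-bromo-4-(tert-butyldimethylsilyloxy)-9-(tert-butyldiphenylsilyloxy)-12-chloro-6,10-dimethyldodeca-2,6,10-trien-1-ol
Conditions: i-Bu2AlH (2.5 equiv), CH2Cl2, −78 °C; aq. potassium sodium tartrate
Reagents that add atoms: none
Why: Reduction of the ester to the primary alcohol (O13) with i-Bu2AlH at low temperature, under which the alkenyl bromide and the allylic chloride should be inert.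

Step 18
Reactants: 22 chloro alcohol
Product: 23 thirteen-membered cyclic ether C6–O–C13 with bromine on C11, C13 trans to C8, 8S OTBS, 3R OTBDPS, 1(10)E, 4Z
Conditions: NaH, n-Bu4NI (cat.), THF (0.003 M, slow addition), rt to 45 °C
Reagents that add atoms: none
Why: Intramolecular Williamson etherification (SN2 of the C13 alkoxide at the primary allylic C6 chloride) under high dilution, a closure known for thirteen-membered diallyl ethers; the alkoxide lies trans to C8 across the alkene and so cannot pick up either silyl group.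

Step 19
Reactants: 23 macrocyclic alkenyl bromide
Product: 24 the same cyclic ether with a methyl ester (C12) on C11, cis to C8
Conditions: Pd(OAc)2 (10 mol %), Xantphos (12 mol %), CO (1 atm), Et3N, MeOH–DMF, 70 °C
Reagents that add atoms: carbon monoxide, [C-]#[O+]; methanol, CO
Why: Palladium-catalysed methoxycarbonylation of the alkenyl bromide (oxidative addition to zerovalent palladium, CO insertion, methanolysis) with retention of geometry, which places C12 cis to C8.

Step 20
Reactants: 24 macrocyclic ester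
Product: 25 the same cyclic ether with hydroxymethyl (C12) on C11: the ring-contraction precursor (3R, 8S)
Conditions: i-Bu2AlH (2.5 equiv), CH2Cl2, −78 °C; aq. potassium sodium tartrate
Reagents that add atoms: none
Why: Ester reduction with i-Bu2AlH to the allylic alcohol, which provides the free C12 hydroxyl that serves as the alkoxide in the next step.

Step 21
Reactants: 25 thirteen-membered cyclic diallyl ether
Product: 28 ten-membered (1(10)E,4Z)-dien-6-ol with 3-hydroxyprop-1-en-2-yl on C7 (CIP 3R,6R,7S,8S), via lithium alkoxide 26 (not isolated), via dilithio species 27 (not isolated)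
Conditions: n-BuLi (2.3 equiv), THF, −78 to −25 °C; then H2O
Reagents that add atoms: none
Why: The first equivalent of n-BuLi gives the C12 alkoxide and the second removes an allylic, ether-activated proton at C6; the C6 carbanion then bonds to C7 while O–C13 breaks, a concerted suprafacial [2,3]-Wittig shift through a five-membered envelope (C6, O, C13, C11, C7). The closest known reaction is this same ring contraction of thirteen-membered diallyl ethers to 6-hydroxy-7-(propen-2-yl)cyclodeca-1(10),4-dienes. The ten-membered ring closes transannularly: C6 and C7 are already held in one ring, which shrinks from thirteen to ten atoms as O, C13 and C11 leave the ring path, so no dilution is needed. C6 and C7 are set together: the E C7=C11 bond with C5 exo on the envelope gives the anti H6/H7 relation, and the face of C7 is fixed by C8, whose hydrogen lies in the alkene plane (A(1,3) strain with C12) so that ring carbon C9 sits on the attacked face and the silyloxy group anti to the new bond, pseudo-equatorial on the forming ring, while the C3 silyloxy group, outside the ring with H3 eclipsing C4=C5, should be matched with this sense. The step needs lithiation at C6 and not at C13: the C12 alkoxide penalises a second negative charge on the same allyl unit, and a C13 anion could only shift onto the fully substituted C4. Both points rest on conformational reasoning and are what the first experiments must confirm.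

Step 22
Reactants: 28 ring-contracted diol
Product: 31 6,12-lactone (α-methylene-γ-butyrolactone) with 8S OTBS and 3R OTBDPS, via hydroxy enal 29 (not isolated), via lactol 30 (not isolated)
Conditions: TEMPO (0.2 equiv), PhI(OAc)2 (2.5 equiv), CH2Cl2, rt
Reagents that add atoms: none
Why: Oxidative lactonisation of a 2-methylene-1,4-diol, in which nitroxyl-catalysed oxidation takes the primary allylic alcohol to the enal, the C6 hydroxyl closes the five-membered lactol and a second oxidation gives the lactone, the C8 silyl ether leaving O6 as the only partner.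

Step 23
Reactants: 31 lactone
Product: 32 lactone with free 8S hydroxyl (3R OTBDPS kept)
Conditions: HF·pyridine, pyridine, THF, 0 °C to rt
Reagents that add atoms: none
Why: Selective desilylation, the secondary TBS ether being cleaved by HF·pyridine much faster than the allylic TBDPS ether at C3.

Step 24
Reactants: 32 8S alcohol
Product: 33 8R isovalerate (3-methylbutanoate) of the lactone, 3R OTBDPS
Conditions: PPh3, DIAD, 3-methylbutanoic acid, toluene, 0 °C to rt
Reagents that add atoms: 3-methylbutanoic acid, CC(C)CC(=O)O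
Why: Mitsunobu esterification, in which the alkoxyphosphonium ion at C8 is displaced by isovalerate in an SN2 step that inverts C8 from S to the R configuration of the target while installing the ester.

Step 25
Reactants: 33 8R isovalerate
Product: 34 (1R,10R)-1,10-epoxide of 33
Conditions: mCPBA, NaHCO3, CH2Cl2, 0 °C
Reagents that add atoms: 3-chloroperbenzoic acid, OOC(=O)c1cccc(Cl)c1
Why: Prilezhaev epoxidation, in which the peracid should choose the isolated, electron-rich C1=C10 bond (C4=C5 is flanked by two allylic oxygens, C11=C13 is conjugated) and its outer face on the ten-membered ring, the E geometry being transferred to the trans epoxide with 1R,10R.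

Step 26
Reactants: 34 epoxide
Product: 35 CNP0300193.1 (target)
Conditions: n-Bu4NF, AcOH (1:1), THF, 0 °C to rt
Reagents that add atoms: none
Why: Fluoride-mediated cleavage of the last silyl ether, buffered with acetic acid so that the epoxide, the ester and the methylene lactone are not exposed to base.

Compound list
1 | (R)-glycidol, (2R)-oxiran-2-ylmethanol | OC[C@@H]1CO1 | starting material
2 | (S)-2-[(4-methoxybenzyloxy)methyl]oxirane | COc1ccc(COC[C@@H]2CO2)cc1 | intermediate
3 | (S)-1-(4-methoxybenzyloxy)pent-4-yn-2-ol (carbinol carbon is C8) | COc1ccc(COC[C@@H](O)CC#C)cc1 | intermediate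
4 | (S)-tert-butyl{[1-(4-methoxybenzyloxy)pent-4-yn-2-yl]oxy}dimethylsilane | COc1ccc(COC[C@@H](O[Si](C)(C)C(C)(C)C)CC#C)cc1 | intermediate
5 | dimethyl[(1E,4S)-4-(tert-butyldimethylsilyloxy)-5-(4-methoxybenzyloxy)-2-methylpent-1-en-1-yl]alane | COc1ccc(COC[C@@H](O[Si](C)(C)C(C)(C)C)C/C(C)=C/[Al](C)C)cc1 | intermediate (not isolated)
6 | lithium n-butyl alanate of 5 | [Li+].COc1ccc(COC[C@@H](O[Si](C)(C)C(C)(C)C)C/C(C)=C/[Al-](C)(C)CCCC)cc1 | intermediate (not isolated)
7 | (3E,6S)-6-(tert-butyldimethylsilyloxy)-7-(4-methoxybenzyloxy)-4-methylhept-3-en-1-ol | COc1ccc(COC[C@@H](O[Si](C)(C)C(C)(C)C)C/C(C)=C/CCO)cc1 | intermediate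
8 | but-2-yn-1-ol | CC#CCO | starting material
9 | sodium bis(2-methoxyethoxy)alanate with aluminium bound to C4 and O6 in a five-membered ring (hydroalumination adduct of 8) | [Na+].CC1=CCO[Al-]1(OCCOC)OCCOC | intermediate (not isolated)
10 | (Z)-3-iodobut-2-en-1-ol | C/C(I)=C/CO | intermediate
11 | (Z)-tert-butyl[(3-iodobut-2-en-1-yl)oxy]dimethylsilane | C/C(I)=C/CO[Si](C)(C)C(C)(C)C | intermediate
12 | (3E,6S)-6-(tert-butyldimethylsilyloxy)-7-(4-methoxybenzyloxy)-4-methylhept-3-enal | COc1ccc(COC[C@@H](O[Si](C)(C)C(C)(C)C)C/C(C)=C/CC=O)cc1 | intermediate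
13 | (2Z,6E,9S)-1,9-bis(tert-butyldimethylsilyloxy)-10-(4-methoxybenzyloxy)-3,7-dimethyldeca-2,6-dien-4-ol, both epimers at C4 of the chain (C3 in germacrane numbers) | COc1ccc(COC[C@@H](O[Si](C)(C)C(C)(C)C)C/C(C)=C/CC(O)/C(C)=C\CO[Si](C)(C)C(C)(C)C)cc1 | intermediate
14 | (2Z,6E,9S)-1,9-bis(tert-butyldimethylsilyloxy)-10-(4-methoxybenzyloxy)-3,7-dimethyldeca-2,6-dien-4-one | COc1ccc(COC[C@@H](O[Si](C)(C)C(C)(C)C)C/C(C)=C/CC(=O)/C(C)=C\CO[Si](C)(C)C(C)(C)C)cc1 | intermediate
15 | (2Z,4R,6E,9S)-1,9-bis(tert-butyldimethylsilyloxy)-10-(4-methoxybenzyloxy)-3,7-dimethyldeca-2,6-dien-4-ol | COc1ccc(COC[C@@H](O[Si](C)(C)C(C)(C)C)C/C(C)=C/C[C@@H](O)/C(C)=C\CO[Si](C)(C)C(C)(C)C)cc1 | intermediate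
16 | tert-butyldiphenylsilyl ether of 15 at the C4 hydroxyl of the chain | COc1ccc(COC[C@@H](O[Si](C)(C)C(C)(C)C)C/C(C)=C/C[C@@H](O[Si](c2ccccc2)(c2ccccc2)C(C)(C)C)/C(C)=C\CO[Si](C)(C)C(C)(C)C)cc1 | intermediate
17 | (2S,4E,7R,8Z)-2,10-bis(tert-butyldimethylsilyloxy)-7-(tert-butyldiphenylsilyloxy)-4,8-dimethyldeca-4,8-dien-1-ol | OC[C@@H](O[Si](C)(C)C(C)(C)C)C/C(C)=C/C[C@@H](O[Si](c1ccccc1)(c1ccccc1)C(C)(C)C)/C(C)=C\CO[Si](C)(C)C(C)(C)C | intermediate
18 | (2S,4E,7R,8Z)-2,10-bis(tert-butyldimethylsilyloxy)-7-(tert-butyldiphenylsilyloxy)-4,8-dimethyldeca-4,8-dienal | O=C[C@@H](O[Si](C)(C)C(C)(C)C)C/C(C)=C/C[C@@H](O[Si](c1ccccc1)(c1ccccc1)C(C)(C)C)/C(C)=C\CO[Si](C)(C)C(C)(C)C | intermediate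
19 | ethyl (2Z,4S,6E,9R,10Z)-2-bromo-4,12-bis(tert-butyldimethylsilyloxy)-9-(tert-butyldiphenylsilyloxy)-6,10-dimethyldodeca-2,6,10-trienoate | CCOC(=O)/C(Br)=C/[C@@H](O[Si](C)(C)C(C)(C)C)C/C(C)=C/C[C@@H](O[Si](c1ccccc1)(c1ccccc1)C(C)(C)C)/C(C)=C\CO[Si](C)(C)C(C)(C)C | intermediate
20 | ethyl (2Z,4S,6E,9R,10Z)-2-bromo-4-(tert-butyldimethylsilyloxy)-9-(tert-butyldiphenylsilyloxy)-12-hydroxy-6,10-dimethyldodeca-2,6,10-trienoate | CCOC(=O)/C(Br)=C/[C@@H](O[Si](C)(C)C(C)(C)C)C/C(C)=C/C[C@@H](O[Si](c1ccccc1)(c1ccccc1)C(C)(C)C)/C(C)=C\CO | intermediate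
21 | ethyl (2Z,4S,6E,9R,10Z)-2-bromo-4-(tert-butyldimethylsilyloxy)-9-(tert-butyldiphenylsilyloxy)-12-chloro-6,10-dimethyldodeca-2,6,10-trienoate | CCOC(=O)/C(Br)=C/[C@@H](O[Si](C)(C)C(C)(C)C)C/C(C)=C/C[C@@H](O[Si](c1ccccc1)(c1ccccc1)C(C)(C)C)/C(C)=C\CCl | intermediate
22 | (2Z,4S,6E,9R,10Z)-2-bromo-4-(tert-butyldimethylsilyloxy)-9-(tert-butyldiphenylsilyloxy)-12-chloro-6,10-dimethyldodeca-2,6,10-trien-1-ol | OC/C(Br)=C/[C@@H](O[Si](C)(C)C(C)(C)C)C/C(C)=C/C[C@@H](O[Si](c1ccccc1)(c1ccccc1)C(C)(C)C)/C(C)=C\CCl | intermediate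
23 | thirteen-membered cyclic ether (ring O, C13, C11, C7, C8, C9, C10, C1, C2, C3, C4, C5, C6) with Br on C11, C13 trans to C8, 1(10)E, 4Z, 8S OTBS, 3R OTBDPS | O1C/C(Br)=C/[C@@H](O[Si](C)(C)C(C)(C)C)C/C(C)=C/C[C@@H](O[Si](c2ccccc2)(c2ccccc2)C(C)(C)C)/C(C)=C\C1 | intermediate
24 | the cyclic ether of 23 with CO2CH3 (C12) in place of Br | O1C/C(C(=O)OC)=C/[C@@H](O[Si](C)(C)C(C)(C)C)C/C(C)=C/C[C@@H](O[Si](c2ccccc2)(c2ccccc2)C(C)(C)C)/C(C)=C\C1 | intermediate
25 | the cyclic ether of 23 with CH2OH (C12) in place of Br; precursor of the ring contraction (3R, 8S) | O1C/C(CO)=C/[C@@H](O[Si](C)(C)C(C)(C)C)C/C(C)=C/C[C@@H](O[Si](c2ccccc2)(c2ccccc2)C(C)(C)C)/C(C)=C\C1 | intermediate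
26 | lithium C12 alkoxide of 25 | O1C/C(C[O-])=C/[C@@H](O[Si](C)(C)C(C)(C)C)C/C(C)=C/C[C@@H](O[Si](c2ccccc2)(c2ccccc2)C(C)(C)C)/C(C)=C\C1.[Li+] | intermediate (not isolated)
27 | dilithio species of 25, alkoxide at O12 and carbanion at C6 | O1C/C(C[O-])=C/[C@@H](O[Si](C)(C)C(C)(C)C)C/C(C)=C/C[C@@H](O[Si](c2ccccc2)(c2ccccc2)C(C)(C)C)/C(C)=C\[CH-]1.[Li+].[Li+] | intermediate (not isolated)
28 | ten-membered (1(10)E,4Z)-dien-6-ol with 3-hydroxyprop-1-en-2-yl on C7, 3-OTBDPS, 8-OTBS; CIP 3R,6R,7S,8S (C6 and C7 as in the target, C8 epimeric) | O[C@@H]1/C=C(/C)[C@H](O[Si](c2ccccc2)(c2ccccc2)C(C)(C)C)C/C=C(\C)C[C@H](O[Si](C)(C)C(C)(C)C)[C@H]1C(=C)CO | intermediate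
29 | C12 aldehyde (enal) of 28 | O[C@@H]1/C=C(/C)[C@H](O[Si](c2ccccc2)(c2ccccc2)C(C)(C)C)C/C=C(\C)C[C@H](O[Si](C)(C)C(C)(C)C)[C@H]1C(=C)C=O | intermediate (not isolated)
30 | 6,12-lactol of 29 (C12 epimers) | C=C1C(O)O[C@@H]2/C=C(/C)[C@H](O[Si](c3ccccc3)(c3ccccc3)C(C)(C)C)C/C=C(\C)C[C@H](O[Si](C)(C)C(C)(C)C)[C@@H]12 | intermediate (not isolated)
31 | (1(10)E,4Z)-germacra-1(10),4,11(13)-trien-12,6-olide with 3-OTBDPS and 8-OTBS; CIP 3R,6R,7S,8S | C=C1C(=O)O[C@@H]2/C=C(/C)[C@H](O[Si](c3ccccc3)(c3ccccc3)C(C)(C)C)C/C=C(\C)C[C@H](O[Si](C)(C)C(C)(C)C)[C@@H]12 | intermediate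
32 | the lactone of 31 with free 8-hydroxyl; CIP 3R,6R,7R,8S | C=C1C(=O)O[C@@H]2/C=C(/C)[C@H](O[Si](c3ccccc3)(c3ccccc3)C(C)(C)C)C/C=C(\C)C[C@H](O)[C@@H]12 | intermediate
33 | 8-O-(3-methylbutanoyl) lactone with 3-OTBDPS; CIP 3R,6R,7R,8R | C=C1C(=O)O[C@@H]2/C=C(/C)[C@H](O[Si](c3ccccc3)(c3ccccc3)C(C)(C)C)C/C=C(\C)C[C@@H](OC(=O)CC(C)C)[C@@H]12 | intermediate
34 | 1,10-epoxide of 33; CIP 1R,3R,6R,7R,8R,10R | C=C1C(=O)O[C@@H]2/C=C(/C)[C@H](O[Si](c3ccccc3)(c3ccccc3)C(C)(C)C)C[C@H]3O[C@]3(C)C[C@@H](OC(=O)CC(C)C)[C@@H]12 | intermediate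
35 | CNP0300193.1: (4Z)-1,10-epoxy-3-hydroxy-8-(3-methylbutanoyloxy)germacra-4,11(13)-dien-12,6-olide, 1R,3R,6R,7R,8R,10R | C=C1C(=O)O[C@@H]2/C=C(/C)[C@H](O)C[C@H]3O[C@]3(C)C[C@@H](OC(=O)CC(C)C)[C@@H]12 | target

Total step count: 26 steps. Longest linear sequence: 24 steps (from 1 through steps 1–4 and 7–26; steps 5 and 6 make the side fragment 11).

Steps most likely to fail

1. Step 21. What may go wrong: the carbanion may add to the other face of C7=C11 (syn to the C8 silyloxy group), or the influences of C3 and C8 may oppose each other, so that the 6,7-bis-epimer or mixtures form; lithiation at C13 would in addition give ring isomers. The fallback carries C8 with the configuration of the target through the contraction and needs no inversion at the end. It sets out from 23: HF·pyridine removes the C8 silyl group to give the macrocyclic bromo alcohol F1; Mitsunobu inversion with 4-nitrobenzoic acid gives the 8R 4-nitrobenzoate F2; K2CO3 in MeOH frees the 8R alcohol F3; TBSOTf and 2,6-lutidine give the 8R silyl ether F4; carbonylation as in step 19 gives the methyl ester F5 and reduction as in step 20 the C12 alcohol F6; the ring contraction as in step 21 would then give the diol F7 with all centres as in the target; lactonisation as in step 22 gives the lactone F8 and desilylation as in step 23 the 8R alcohol F9; acylation with 3-methylbutanoic anhydride and DMAP, with retention, comes back to the route at 33.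

2. Step 24. What may go wrong: loss of the activated C8 oxygen by elimination toward C9, or no displacement at the hindered carbinol. The fallback inverts C8 by oxidation and reduction instead of SN2. It sets out from 32: Dess–Martin oxidation gives the C8 ketone F10; reduction with NaBH4 and CeCl3 at −78 °C, with hydride arriving on the outer face anti to C11, should give the 8R alcohol F9; acylation with 3-methylbutanoic anhydride and DMAP comes back to the route at 33.

3. Step 25. What may go wrong: attack of the peracid on the other face of C1=C10, or loss of site selectivity toward C4=C5. The fallback replaces substrate control by reagent control. It sets out from 33: Shi epoxidation with the D-fructose-derived ketone and KHSO5 in buffered aqueous acetonitrile, a catalyst that gives R,R epoxides from E trisubstituted alkenes, comes back to the route at 34 and makes no new compound.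

Further compounds
F1 | step 21 | cyclic ether of 23 with free 8S hydroxyl | O1C/C(Br)=C/[C@@H](O)C/C(C)=C/C[C@@H](O[Si](c2ccccc2)(c2ccccc2)C(C)(C)C)/C(C)=C\C1
F2 | step 21 | 8R 4-nitrobenzoate of the cyclic bromo ether | O1C/C(Br)=C/[C@H](OC(=O)c2ccc(cc2)[N+](=O)[O-])C/C(C)=C/C[C@@H](O[Si](c3ccccc3)(c3ccccc3)C(C)(C)C)/C(C)=C\C1
F3 | step 21 | cyclic bromo ether with free 8R hydroxyl | O1C/C(Br)=C/[C@H](O)C/C(C)=C/C[C@@H](O[Si](c2ccccc2)(c2ccccc2)C(C)(C)C)/C(C)=C\C1
F4 | step 21 | C8 epimer of 23 (8R OTBS) | O1C/C(Br)=C/[C@H](O[Si](C)(C)C(C)(C)C)C/C(C)=C/C[C@@H](O[Si](c2ccccc2)(c2ccccc2)C(C)(C)C)/C(C)=C\C1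
F5 | step 21 | C8 epimer of 24 (8R OTBS, C12 methyl ester) | O1C/C(C(=O)OC)=C/[C@H](O[Si](C)(C)C(C)(C)C)C/C(C)=C/C[C@@H](O[Si](c2ccccc2)(c2ccccc2)C(C)(C)C)/C(C)=C\C1
F6 | step 21 | C8 epimer of 25 (8R OTBS, C12 hydroxymethyl) | O1C/C(CO)=C/[C@H](O[Si](C)(C)C(C)(C)C)C/C(C)=C/C[C@@H](O[Si](c2ccccc2)(c2ccccc2)C(C)(C)C)/C(C)=C\C1
F7 | step 21 | C8 epimer of 28, all centres as in the target (CIP 3R,6R,7S,8R) | O[C@@H]1/C=C(/C)[C@H](O[Si](c2ccccc2)(c2ccccc2)C(C)(C)C)C/C=C(\C)C[C@@H](O[Si](C)(C)C(C)(C)C)[C@H]1C(=C)CO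
F8 | step 21 | C8 epimer of 31 (8R OTBS lactone) | C=C1C(=O)O[C@@H]2/C=C(/C)[C@H](O[Si](c3ccccc3)(c3ccccc3)C(C)(C)C)C/C=C(\C)C[C@@H](O[Si](C)(C)C(C)(C)C)[C@@H]12
F9 | step 21 | C8 epimer of 32 (lactone with free 8R hydroxyl) | C=C1C(=O)O[C@@H]2/C=C(/C)[C@H](O[Si](c3ccccc3)(c3ccccc3)C(C)(C)C)C/C=C(\C)C[C@@H](O)[C@@H]12
F10 | step 24 | C8 ketone of the lactone (3R OTBDPS) | C=C1C(=O)O[C@@H]2/C=C(/C)[C@H](O[Si](c3ccccc3)(c3ccccc3)C(C)(C)C)C/C=C(\C)CC(=O)[C@@H]12
F0 | step 25 | none | none
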